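## Structural features

The target is a 1,2,3,5-tetrasubstituted cyclopentane. Its ring atoms are numbered here C1 (bearing the CH2O–acyl group), C2 (methyl), C3 (acyloxy), C4 (methylene) and C5 (bearing the 1,3-dihydroxypropan-2-yl group). The four stereocentres C5, C1, C2 and C3 are contiguous and alternate up and down (5R,1S,2R,3R), so every neighbouring pair of substituents is trans. Both acylated oxygens carry the same acid, (3S,4E)-4-formyl-3-(2-oxoethyl)hex-4-enoic acid, whose single stereocentre lies between an E-configured 2-ethylidene enal and a CH2CHO arm. The fragile parts are these 1,5-dialdehydes (an electrophilic enal and an enolisable aldehyde), the two esters (which exclude basic or hydridic reagents late in the route) and the free 1,3-diol (which must be kept apart from the two hydroxyls that are acylated). The real difficulty is twofold: setting four ring centres all-trans, including C1 between two substituted carbons, and releasing four aldehydes and a diol at the end without touching the esters. The key step exploits the C2–C3 ring bond. Opened there, the ring is an aldehyde (C3) tethered through C4 and C5 to a C1 alkenyl unit carrying an ethylidene group (C2 and its methyl) and a CH2–heteroatom group. This is the same 2-ethylidene unit as in both acyl chains, so one alkenyl building block serves ring and side chains.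

## Logic of the disconnections

36 back to 33. No skeletal bond is cut. The free diol is traced back to its acetonide (35), the four aldehydes to four primary alcohols (34) and these to four silyl ethers (33). The reason is that neither the dialdehydes nor the free diol can be carried through an esterification. The gain is that 33 holds only esters, silyl ethers and one acetal. The demand is that steps 21 to 23 are non-basic and the diol appears last.

33 to 26 and 31. The two ester carbon–oxygen bonds (at the C1 methylene oxygen and at the C3 oxygen) are cut. Both acyl groups are identical, so one acid is used twice. The gain is a small core diol and an acid with one stereocentre. The demand is that the hindered C3 hydroxyl is acylated while the other two hydroxyls of the core stay masked; 31 has no α-stereocentre that activation could scramble.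

31 to 28, then to 27 and 8. The hydroxy acid is closed back to a δ-lactone, and the bond between the acyl stereocentre and the alkenyl carbon is cut. The lactone carbonyl and ring oxygen are exactly the later carboxyl and CH2CHO arm, and a cyclic enoate is the best acceptor for an alkenyl–rhodium species. The gain is a commercial achiral lactone plus 8. The demand is that the catalyst alone sets the (S) centre and leaves the alkene geometry of 8 intact.

26 to 19 (through 25, 24, 22, 20). The C1 hydrogen and the hydroxyl of the C1 branch are removed, so that the hydroxymethyl group becomes an exocyclic methylidene. The ring closure leaves exactly this group, and an aldehyde at C1 lets thermodynamics choose the all-trans arrangement. The gain is one stereocentre less. The demand is anti-Markovnikov hydroboration, epimerisation at C1 only, and a protected C3 oxygen during the oxidation.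

19 to 18. The C2–C3 ring bond is cut. This removes the ring and two stereocentres at once and leaves an open chain with one stereocentre and the ethylidene/CH2Br alkenyl unit. The demand is γ-selective, closed-transition-state allylation with retention of alkene geometry and with facial control from the single resident centre.

18 to 14 (through 17, 15), then to 13 and 8. The aldehyde is traced to a methyl ester and the bromide to a silyl ether; then the bond between the stereocentre and the alkenyl carbon is cut, the same bond type as in 28. The gain is the achiral acceptor 13 and the shared reagent 8. The demand is catalyst control of the only stereocentre. The bromide must also be installed before the aldehyde is released, because a free allylic hydroxyl and the aldehyde would close to a lactol.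

13 to 11 and 12, then 10 and 9. The enoate double bond is cut by olefination, the aldehyde is traced to the alcohol and the acetonide to the triol. The gain is three commodity compounds. The demand is mild base in the olefination, since 11 is a β-alkoxy aldehyde.

8 to 5, 4, 3 and 1. The carbon–boron bond is traced to a carbon–bromine bond, the silyl ether to the alcohol, the alcohol to the aldehyde, and the vinylic bromide to the parent enal. The gain is a four-carbon commodity aldehyde. The demand is that the Z geometry fixed in step 1 is kept through halogen–metal exchange.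

## Other disconnections considered

Alternative 1: The cut removes the C2–CH3 bond and the C1–CH2OH bond from a cyclopentanone whose carbonyl carbon is the later C5. In the forward step a methyl cuprate adds to the β-carbon of (4R)-4-{[TBS]oxy}cyclopent-2-en-1-one A1 anti to the silyloxy group. The enolate is then trapped by a one-carbon aldehyde electrophile anti to the new methyl group, which would give (2S,3R,4R)-4-{[TBS]oxy}-2-(hydroxymethyl)-3-methylcyclopentan-1-one A2.
- In favour: this is substrate-controlled addition chemistry with strong precedent and needs no asymmetric catalysis for the ring. On stereocentres set per step it is better than the chosen plan: C1, C2 and C3 arise in one operation, against two centres in step 12 and a third only through steps 14 to 16.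
- Against: A2 is a β-hydroxy ketone that can lose water, and its regioisomeric enolate can expel the silyloxy group. C5 and its three-carbon branch would still have to be built from the ketone carbon by olefination and a face-selective reduction, with C1 now epimerisable next to the carbonyl.
- Comparison: the key step itself is the equal of the chromium closure in reliability. Structurally it leaves the hardest centre unsolved, the step count after A2 is expected to be no lower than after 19, and the alkenyl building block is not shared.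

Alternative 2: The cut is the C1–C5 ring bond. In the forward step a secondary-amine catalyst converts the aldehyde of dimethyl 2-[(3R,4R)-3-{[TBS]oxy}-4-methyl-6-oxohexylidene]propanedioate A3 into an enamine, which adds 5-exo-trig to the alkylidene malonate. This would give dimethyl 2-[(1R,2S,3R,4R)-4-{[TBS]oxy}-2-formyl-3-methylcyclopentyl]propanedioate A4.
- In favour: A4 has all four ring centres and the right oxidation pattern (formyl for the C1 arm, malonate for the C5 branch). C1 and C5 are formed trans directly, and on this point it is better than the chosen plan, which needs steps 14 to 16 to set C1.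
- Against: A3 must already contain the syn-related methyl and silyloxy centres. That calls for a separate asymmetric aldol or crotylation sequence and chain extension at both ends, and the catalyst must match two resident centres.
- Comparison: mechanistically it is catalyst plus substrate control in an enamine Michael addition, against a metal-templated closed transition state under substrate control; both close the ring with two new centres. Step economy is at best equal, and no building block is shared with the acyl chains.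

Alternative 3: The cut is made at both acyl chains, between each stereocentre and its alkenyl carbon, at the very end. In the forward step two equivalents of 8 add to the bis-enoate {(1S,2R,3R,5R)-5-(2,2-dimethyl-1,3-dioxan-5-yl)-2-methyl-3-{[(2E)-5-{[TBS]oxy}pent-2-enoyl]oxy}cyclopentyl}methyl (2E)-5-{[TBS]oxy}pent-2-enoate A5 under a rhodium–diphosphine catalyst. The product would be the tetrakis-silyl diester A6, which is identical with 33.
- In favour: it is the most convergent plan and uses the same reaction type as steps 8 and 18, so it is mechanistically equal. In step count it is about equal, because A5 needs a silyloxypentenoic acid of similar length to 31.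
- Against: two catalyst-controlled additions must both succeed on a late, valuable intermediate. Open-chain E-enoates are poorer acceptors than 27, and incomplete selectivity would give diastereomers that differ only at remote centres and would be hard to separate.
- Comparison: the chosen plan makes the same bond on a small lactone, where the adduct can be purified and its configuration checked before it meets the core.

Key step: step 12

Remark on the chemistry: TBS = tert-butyl(dimethyl)silyl and TES = triethylsilyl; the cyclisation pair is used as (3S,4E)-18 and (1R,2R,4S)-19, whose descriptors are mutually consistent and lead to C5 (R) of 36, so no structure was changed; the sense of induction of (S)-BINAP in steps 8 and 18 is assigned from the α-si binding model for enoates, and the antipodal ligand is taken in that step if a correlation shows the opposite sense; 27 is taken as a commercial compound.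

## Route

Step 1
Reactants: 1 (E)-but-2-enal (crotonaldehyde)
Product: 3 (2Z)-2-bromobut-2-enal, via 2,3-dibromobutanal 2 (not isolated)
Conditions: Br2, CH2Cl2, 0 °C; then Et3N, 0 °C → rt
Reagents that add atoms: bromine, BrBr
Why: Electrophilic bromination of the enal followed by E1cB dehydrobromination; the conjugated 2-bromo enal should form as the more stable Z isomer (bromine cis to methyl, formyl trans to it), which is the geometry every later ethylidene unit inherits.

Step 2
Reactants: 3 (2Z)-2-bromobut-2-enal
Product: 4 (2Z)-2-bromobut-2-en-1-ol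
Conditions: NaBH4, CeCl3·7H2O, MeOH, 0 °C
Reagents that add atoms: none
Why: Luche 1,2-reduction of the enal; the vinylic bromide and the alkene geometry are not affected.

Step 3
Reactants: 4 (2Z)-2-bromobut-2-en-1-ol
Product: 5 {[(2Z)-2-bromobut-2-en-1-yl]oxy}(tert-butyl)dimethylsilane
Conditions: TBSCl, imidazole, CH2Cl2, 0 °C → rt
Reagents that add atoms: tert-butyl(chloro)dimethylsilane, C[Si](C)(Cl)C(C)(C)C
Why: Standard silylation of a primary allylic alcohol; the silyl ether tolerates the organolithium, rhodium and aqueous steps that follow.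

Step 4
Reactants: 5 {[(2Z)-2-bromobut-2-en-1-yl]oxy}(tert-butyl)dimethylsilane
Product: 8 [(2E)-1-{[TBS]oxy}but-2-en-2-yl]boronic acid, via alkenyllithium 6 (not isolated), via lithium triisopropoxyborate 7 (not isolated)
Conditions: t-BuLi (2.1 equiv), Et2O, −78 °C; B(Oi-Pr)3, −78 °C → rt; dilute aq. HCl to pH 5, 0 °C
Reagents that add atoms: triisopropyl borate, CC(C)OB(OC(C)C)OC(C)C; water, O
Why: Bromine–lithium exchange with retention of alkene geometry, borylation and hydrolysis of the borate; at −78 °C the 2-lithio allyl silyl ether should neither eliminate nor transfer silicon. The descriptor changes from Z to E only because boron ranks below carbon.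

Step 5
Reactants: 9 2-(hydroxymethyl)propane-1,3-diol
Product: 10 (2,2-dimethyl-1,3-dioxan-5-yl)methanol
Conditions: 2,2-dimethoxypropane, p-TsOH·H2O (cat.), THF, rt; Et3N quench
Reagents that add atoms: 2,2-dimethoxypropane, COC(C)(C)OC
Why: Acid-catalysed transacetalisation; the six-membered acetonide is the only monomeric ketal this triol can form, so one hydroxymethyl group stays free.

Step 6
Reactants: 10 (2,2-dimethyl-1,3-dioxan-5-yl)methanol
Product: 11 2,2-dimethyl-1,3-dioxane-5-carbaldehyde
Conditions: TEMPO (10 mol %), PhI(OAc)2, CH2Cl2, rt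
Reagents that add atoms: none
Why: Nitroxyl-catalysed oxidation of a primary alcohol stops at the aldehyde without base, so the β-alkoxy aldehyde is not exposed to elimination; it is used crude.

Step 7
Reactants: 11 2,2-dimethyl-1,3-dioxane-5-carbaldehyde; 12 trimethyl phosphonoacetate
Product: 13 methyl (2E)-3-(2,2-dimethyl-1,3-dioxan-5-yl)prop-2-enoate
Conditions: LiCl, DBU, MeCN, 0 °C → rt
Reagents that add atoms: none
Why: Horner–Wadsworth–Emmons olefination under Masamune–Roush conditions; the mild amine base avoids β-elimination and the stabilised phosphonate should give the E-enoate.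

Step 8
Reactants: 13 methyl (2E)-3-(2,2-dimethyl-1,3-dioxan-5-yl)prop-2-enoate; 8 [(2E)-1-{[TBS]oxy}but-2-en-2-yl]boronic acid
Product: 14 methyl (3S,4E)-4-({[TBS]oxy}methyl)-3-(2,2-dimethyl-1,3-dioxan-5-yl)hex-4-enoate
Conditions: 8 (2.5 equiv), [Rh(OH)((S)-BINAP)]2 (3 mol % Rh), dioxane/H2O 10:1, 40 °C
Reagents that add atoms: none
Why: Hayashi–Miyaura asymmetric 1,4-addition: transmetalation gives an alkenyl complex of monovalent rhodium, the enoate inserts and the oxa-π-allyl species is protonated by water. The ligand should bind the enoate on its α-si face, which places the alkenyl group so that C3 is S; the alkenyl geometry is retained.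

Step 9
Reactants: 14 methyl (3S,4E)-4-({[TBS]oxy}methyl)-3-(2,2-dimethyl-1,3-dioxan-5-yl)hex-4-enoate
Product: 15 methyl (3S,4E)-3-(2,2-dimethyl-1,3-dioxan-5-yl)-4-(hydroxymethyl)hex-4-enoate
Conditions: Bu4NF, AcOH (1:1), THF, 0 °C → rt
Reagents that add atoms: none
Why: Fluoride-induced desilylation; the acetic acid buffer keeps the liberated alkoxide from closing onto the ester as a δ-lactone and leaves the acetonide alone.

Step 10
Reactants: 15 methyl (3S,4E)-3-(2,2-dimethyl-1,3-dioxan-5-yl)-4-(hydroxymethyl)hex-4-enoate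
Product: 17 methyl (3S,4E)-4-(bromomethyl)-3-(2,2-dimethyl-1,3-dioxan-5-yl)hex-4-enoate, via allylic methanesulfonate 16 (not isolated)
Conditions: Ms2O, Et3N, CH2Cl2, −20 °C; then LiBr, THF, 0 °C
Reagents that add atoms: lithium bromide, [Li+].[Br-]; methanesulfonic anhydride, CS(=O)(=O)OS(C)(=O)=O (its atoms remain only in 16)
Why: Sulfonylation followed by SN2 displacement at the primary allylic carbon; no cation or π-allyl species is involved, so the E geometry and the C3 centre are untouched.

Step 11
Reactants: 17 methyl (3S,4E)-4-(bromomethyl)-3-(2,2-dimethyl-1,3-dioxan-5-yl)hex-4-enoate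
Product: 18 (3S,4E)-4-(bromomethyl)-3-(2,2-dimethyl-1,3-dioxan-5-yl)hex-4-enal
Conditions: i-Bu2AlH (1.1 equiv), CH2Cl2, −78 °C; MeOH, then aq. potassium sodium tartrate
Reagents that add atoms: none
Why: Partial reduction of the methyl ester through the aluminium hemiacetal, which is stable at −78 °C; primary allylic bromides are inert to i-Bu2AlH at this temperature. The aldehyde is released last and used at once, so it never coexists with a free allylic hydroxyl.

Step 12
Reactants: 18 (3S,4E)-4-(bromomethyl)-3-(2,2-dimethyl-1,3-dioxan-5-yl)hex-4-enal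
Product: 19 (1R,2R,4S)-4-(2,2-dimethyl-1,3-dioxan-5-yl)-2-methyl-3-methylidenecyclopentan-1-ol
Conditions: CrCl2 (5 equiv), THF, 0 °C → rt, 18 added over several hours to a final concentration of about 0.01 molar
Reagents that add atoms: none
Why: Two equivalents of CrCl2 (divalent chromium) reduce the allylic carbon–bromine bond by two one-electron transfers to a σ-allyl species of trivalent chromium bound at the CH2 terminus, which adds to the tethered aldehyde at its γ-carbon (SE2′) through a closed six-membered transition state with the carbonyl oxygen on chromium. This is an intramolecular Nozaki–Hiyama allylation, closest to the known closures of 2-(halomethyl)allyl aldehydes to methylidenecycloalkanols and, for the stereochemistry, to anti-selective crotylchromium additions. The cyclopentane closes in a 5-exo-trig mode with respect to the carbonyl group, the new bond joining the ethylidene carbon (C2) to the carbonyl carbon (C3) while allyl transposition leaves the methylidene at C1. Because the oxygen must lie in the O–Cr–CH2 bridge of the bicyclo[3.2.1]-like array, the C2/C3 relationship is fixed by the alkene geometry alone: the methyl group, cis to the tether carbon in 18 and equatorial in the chair, ends up trans to the hydroxyl. The resident centre (later C5) decides the face: its dioxanyl group takes the exo position, away from the chromium-bearing bridge and from eclipsing the CH2–Cr carbon, so it is trans to the new hydroxyl and cis to the methyl group, which gives (1R,2R,4S)-19. The selectivities needed are γ- over α-attack, retention of the E-crotyl-type geometry and ring closure over oligomerisation; the first two rest on the preference of chromium for the primary terminus and on the penalty for an axial methyl group facing the chromium ligands in the isomeric allyl species, the third on slow addition at high dilution. The acetonide is inert to CrCl2 and the stereocentre of 18 is β to the aldehyde and not enolisable, so nothing else should change.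

Step 13
Reactants: 19 (1R,2R,4S)-4-(2,2-dimethyl-1,3-dioxan-5-yl)-2-methyl-3-methylidenecyclopentan-1-ol
Product: 20 tert-butyl{[(1R,2R,4S)-4-(2,2-dimethyl-1,3-dioxan-5-yl)-2-methyl-3-methylidenecyclopentyl]oxy}dimethylsilane
Conditions: TBSCl, imidazole, DMF, rt → 40 °C
Reagents that add atoms: tert-butyl(chloro)dimethylsilane, C[Si](C)(Cl)C(C)(C)C
Why: Silylation of the secondary alcohol under non-acidic conditions that leave the acetonide intact; it keeps C3 out of the oxidation in step 15.

Step 14
Reactants: 20 tert-butyl{[(1R,2R,4S)-4-(2,2-dimethyl-1,3-dioxan-5-yl)-2-methyl-3-methylidenecyclopentyl]oxy}dimethylsilane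
Product: 22 [(1R,2R,3R,5R)-3-{[TBS]oxy}-5-(2,2-dimethyl-1,3-dioxan-5-yl)-2-methylcyclopentyl]methanol (hydroxymethyl cis to methyl and dioxanyl; expected main epimer), via B-alkyl-9-BBN adduct 21 (not isolated)
Conditions: 9-BBN (2 equiv), THF, 0 °C → 50 °C; then aq. NaOH, H2O2, 0 °C → rt
Reagents that add atoms: hydrogen peroxide, OO; 9-borabicyclo[3.3.1]nonane, B1C2CCCC1CCC2 (its atoms remain only in 21)
Why: Anti-Markovnikov hydroboration–oxidation of the 1,1-disubstituted alkene; hydrogen should be delivered to C1 from the face opposite the methyl and dioxanyl groups, so the hydroxymethyl group is cis to both. Any C1 epimer is carried on, because C1 is reset in step 15.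

Step 15
Reactants: 22 [(1R,2R,3R,5R)-3-{[TBS]oxy}-5-(2,2-dimethyl-1,3-dioxan-5-yl)-2-methylcyclopentyl]methanol
Product: 24 (1S,2R,3R,5S)-3-{[TBS]oxy}-5-(2,2-dimethyl-1,3-dioxan-5-yl)-2-methylcyclopentane-1-carbaldehyde, via (1R)-epimeric aldehyde 23 (not isolated)
Conditions: (COCl)2, DMSO, CH2Cl2, −78 °C; Et3N, −78 °C → rt; then DBU (1.5 equiv), rt
Reagents that add atoms: none
Why: Swern oxidation, then base-mediated epimerisation through the enolate to the thermodynamic isomer with the formyl group trans to both neighbours. Only C1 is α to the carbonyl and there is no β-leaving group, so no other centre should respond.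

Step 16
Reactants: 24 (1S,2R,3R,5S)-3-{[TBS]oxy}-5-(2,2-dimethyl-1,3-dioxan-5-yl)-2-methylcyclopentane-1-carbaldehyde
Product: 25 [(1S,2R,3R,5R)-3-{[TBS]oxy}-5-(2,2-dimethyl-1,3-dioxan-5-yl)-2-methylcyclopentyl]methanol
Conditions: NaBH4, MeOH, 0 °C
Reagents that add atoms: none
Why: Hydride reduction of the aldehyde at low temperature fixes the C1 configuration reached in step 15.

Step 17
Reactants: 25 [(1S,2R,3R,5R)-3-{[TBS]oxy}-5-(2,2-dimethyl-1,3-dioxan-5-yl)-2-methylcyclopentyl]methanol
Product: 26 (1R,2R,3S,4R)-4-(2,2-dimethyl-1,3-dioxan-5-yl)-3-(hydroxymethyl)-2-methylcyclopentan-1-ol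
Conditions: Bu4NF, THF, rt
Reagents that add atoms: none
Why: Fluoride desilylation of the secondary silyl ether; the acetonide is inert to fluoride, so only the two hydroxyls to be acylated are free.

Step 18
Reactants: 27 5,6-dihydro-2H-pyran-2-one; 8 [(2E)-1-{[TBS]oxy}but-2-en-2-yl]boronic acid
Product: 28 (4S)-4-[(2E)-1-{[TBS]oxy}but-2-en-2-yl]oxan-2-one
Conditions: 8 (2.5 equiv), [Rh(OH)((S)-BINAP)]2 (3 mol % Rh), dioxane/H2O 10:1, 40 °C
Reagents that add atoms: none
Why: The same Hayashi–Miyaura 1,4-addition on a cyclic enoate, a well-behaved acceptor class. α-si binding of the lactone should place the alkenyl group so that C4 is S, and the lactone already holds the later carboxyl and CH2CHO arm.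

Step 19
Reactants: 28 (4S)-4-[(2E)-1-{[TBS]oxy}but-2-en-2-yl]oxan-2-one
Product: 31 (3S,4E)-3-(2-{[TBS]oxy}ethyl)-4-({[TBS]oxy}methyl)hex-4-enoic acid, via lithium hydroxy carboxylate 29 (not isolated), via bis-silylated silyl ester 30 (not isolated)
Conditions: LiOH, THF/H2O, 0 °C → rt, evaporation to dryness; TBSCl, imidazole, DMF, rt; K2CO3, MeOH/THF/H2O, rt; aq. KHSO4 to pH 4
Reagents that add atoms: lithium hydroxide, [Li+].[OH-]; tert-butyl(chloro)dimethylsilane, C[Si](C)(Cl)C(C)(C)C
Why: Saponification of the lactone, persilylation of the salt and selective solvolysis of the labile silyl ester. The hydroxy acid is never acidified, so it cannot relactonise, and the stereocentre is untouched.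

Step 20
Reactants: 26 (1R,2R,3S,4R)-4-(2,2-dimethyl-1,3-dioxan-5-yl)-3-(hydroxymethyl)-2-methylcyclopentan-1-ol; 31 (3S,4E)-3-(2-{[TBS]oxy}ethyl)-4-({[TBS]oxy}methyl)hex-4-enoic acid (2.4 equiv)
Product: 33 {(1S,2R,3R,5R)-5-(2,2-dimethyl-1,3-dioxan-5-yl)-2-methyl-3-{[(3S,4E)-3-(2-{[TBS]oxy}ethyl)-4-({[TBS]oxy}methyl)hex-4-enoyl]oxy}cyclopentyl}methyl (3S,4E)-3-(2-{[TBS]oxy}ethyl)-4-({[TBS]oxy}methyl)hex-4-enoate, via primary mono-ester 32 (not isolated)
Conditions: diisopropylcarbodiimide, DMAP, CH2Cl2, 0 °C → rt
Reagents that add atoms: none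
Why: Steglich esterification; the primary hydroxyl should react first and the hindered secondary one second under acyl-pyridinium catalysis. The acid has no α-stereocentre, so activation cannot epimerise it.

Step 21
Reactants: 33 the tetrakis-TBS diester
Product: 34 {(1S,2R,3R,5R)-5-(2,2-dimethyl-1,3-dioxan-5-yl)-3-{[(3S,4E)-3-(2-hydroxyethyl)-4-(hydroxymethyl)hex-4-enoyl]oxy}-2-methylcyclopentyl}methyl (3S,4E)-3-(2-hydroxyethyl)-4-(hydroxymethyl)hex-4-enoate
Conditions: HF·pyridine, pyridine, THF, 0 °C → rt
Reagents that add atoms: none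
Why: Buffered fluoride desilylation of four primary silyl ethers; esters and acetonide are inert. The near-neutral medium is chosen so that the δ-hydroxy esters do not lactonise, and the tetraol is oxidised at once.

Step 22
Reactants: 34 the tetraol diester
Product: 35 {(1S,2R,3R,5R)-5-(2,2-dimethyl-1,3-dioxan-5-yl)-3-{[(3S,4E)-4-formyl-3-(2-oxoethyl)hex-4-enoyl]oxy}-2-methylcyclopentyl}methyl (3S,4E)-4-formyl-3-(2-oxoethyl)hex-4-enoate
Conditions: Dess–Martin periodinane (6 equiv), NaHCO3, CH2Cl2, 0 °C → rt
Reagents that add atoms: none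
Why: Dess–Martin oxidation of all four primary alcohols under buffered, non-basic conditions; the allylic alcohols should give the E-enals without isomerisation and the acyl stereocentres are not α to any carbonyl.

Step 23
Reactants: 35 the tetra-aldehyde acetonide
Product: 36 {(1S,2R,3R,5R)-5-(1,3-dihydroxypropan-2-yl)-3-{[(3S,4E)-4-formyl-3-(2-oxoethyl)hex-4-enoyl]oxy}-2-methylcyclopentyl}methyl (3S,4E)-4-formyl-3-(2-oxoethyl)hex-4-enoate
Conditions: AcOH/H2O 4:1, rt, dilute; removal of solvent below rt
Reagents that add atoms: none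
Why: Acid-catalysed hydrolysis of the 1,3-dioxane acetonide; esters and aldehydes tolerate aqueous acetic acid and no base is used, so the diol is released last.

## Compound list

1 | (E)-but-2-enal (crotonaldehyde) | C/C=C/C=O | starting material
2 | rac-(2R,3S)-2,3-dibromobutanal (anti adduct; one enantiomer drawn) | C[C@H](Br)[C@H](Br)C=O | intermediate (not isolated)
3 | (2Z)-2-bromobut-2-enal | C/C=C(\Br)C=O | intermediate
4 | (2Z)-2-bromobut-2-en-1-ol | C/C=C(\Br)CO | intermediate
5 | {[(2Z)-2-bromobut-2-en-1-yl]oxy}(tert-butyl)dimethylsilane | C/C=C(\Br)CO[Si](C)(C)C(C)(C)C | intermediate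
6 | [(2E)-1-{[TBS]oxy}but-2-en-2-yl]lithium | C/C=C(\[Li])CO[Si](C)(C)C(C)(C)C | intermediate (not isolated)
7 | lithium [(2E)-1-{[TBS]oxy}but-2-en-2-yl]tri(propan-2-yloxy)borate | [Li+].C/C=C(/CO[Si](C)(C)C(C)(C)C)[B-](OC(C)C)(OC(C)C)OC(C)C | intermediate (not isolated)
8 | [(2E)-1-{[TBS]oxy}but-2-en-2-yl]boronic acid | C/C=C(/CO[Si](C)(C)C(C)(C)C)B(O)O | intermediate
9 | 2-(hydroxymethyl)propane-1,3-diol | OCC(CO)CO | starting material
10 | (2,2-dimethyl-1,3-dioxan-5-yl)methanol | OCC1COC(C)(C)OC1 | intermediate
11 | 2,2-dimethyl-1,3-dioxane-5-carbaldehyde | O=CC1COC(C)(C)OC1 | intermediate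
12 | trimethyl phosphonoacetate | COC(=O)CP(=O)(OC)OC | starting material
13 | methyl (2E)-3-(2,2-dimethyl-1,3-dioxan-5-yl)prop-2-enoate | COC(=O)/C=C/C1COC(C)(C)OC1 | intermediate
14 | methyl (3S,4E)-4-({[TBS]oxy}methyl)-3-(2,2-dimethyl-1,3-dioxan-5-yl)hex-4-enoate | COC(=O)C[C@@H](C1COC(C)(C)OC1)/C(CO[Si](C)(C)C(C)(C)C)=C\C | intermediate
15 | methyl (3S,4E)-3-(2,2-dimethyl-1,3-dioxan-5-yl)-4-(hydroxymethyl)hex-4-enoate | COC(=O)C[C@@H](C1COC(C)(C)OC1)/C(CO)=C\C | intermediate
16 | methyl (3S,4E)-3-(2,2-dimethyl-1,3-dioxan-5-yl)-4-{[(methanesulfonyl)oxy]methyl}hex-4-enoate | COC(=O)C[C@@H](C1COC(C)(C)OC1)/C(COS(C)(=O)=O)=C\C | intermediate (not isolated)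
17 | methyl (3S,4E)-4-(bromomethyl)-3-(2,2-dimethyl-1,3-dioxan-5-yl)hex-4-enoate | COC(=O)C[C@@H](C1COC(C)(C)OC1)/C(CBr)=C\C | intermediate
18 | (3S,4E)-4-(bromomethyl)-3-(2,2-dimethyl-1,3-dioxan-5-yl)hex-4-enal | O=CC[C@@H](C1COC(C)(C)OC1)/C(CBr)=C\C | intermediate
19 | (1R,2R,4S)-4-(2,2-dimethyl-1,3-dioxan-5-yl)-2-methyl-3-methylidenecyclopentan-1-ol | C=C1[C@@H](C)[C@H](O)C[C@H]1C2COC(C)(C)OC2 | intermediate
20 | tert-butyl{[(1R,2R,4S)-4-(2,2-dimethyl-1,3-dioxan-5-yl)-2-methyl-3-methylidenecyclopentyl]oxy}dimethylsilane | C=C1[C@@H](C)[C@H](O[Si](C)(C)C(C)(C)C)C[C@H]1C2COC(C)(C)OC2 | intermediate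
21 | 9-{[(1R,2R,3R,5R)-3-{[TBS]oxy}-5-(2,2-dimethyl-1,3-dioxan-5-yl)-2-methylcyclopentyl]methyl}-9-borabicyclo[3.3.1]nonane | B1(C[C@H]2[C@@H](C)[C@H](O[Si](C)(C)C(C)(C)C)C[C@H]2C2COC(C)(C)OC2)C2CCCC1CCC2 | intermediate (not isolated)
22 | [(1R,2R,3R,5R)-3-{[TBS]oxy}-5-(2,2-dimethyl-1,3-dioxan-5-yl)-2-methylcyclopentyl]methanol | OC[C@H]1[C@@H](C)[C@H](O[Si](C)(C)C(C)(C)C)C[C@H]1C2COC(C)(C)OC2 | intermediate
23 | (1R,2R,3R,5S)-3-{[TBS]oxy}-5-(2,2-dimethyl-1,3-dioxan-5-yl)-2-methylcyclopentane-1-carbaldehyde | O=C[C@H]1[C@@H](C)[C@H](O[Si](C)(C)C(C)(C)C)C[C@H]1C2COC(C)(C)OC2 | intermediate (not isolated)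
24 | (1S,2R,3R,5S)-3-{[TBS]oxy}-5-(2,2-dimethyl-1,3-dioxan-5-yl)-2-methylcyclopentane-1-carbaldehyde | O=C[C@@H]1[C@@H](C)[C@H](O[Si](C)(C)C(C)(C)C)C[C@H]1C2COC(C)(C)OC2 | intermediate
25 | [(1S,2R,3R,5R)-3-{[TBS]oxy}-5-(2,2-dimethyl-1,3-dioxan-5-yl)-2-methylcyclopentyl]methanol | OC[C@@H]1[C@@H](C)[C@H](O[Si](C)(C)C(C)(C)C)C[C@H]1C2COC(C)(C)OC2 | intermediate
26 | (1R,2R,3S,4R)-4-(2,2-dimethyl-1,3-dioxan-5-yl)-3-(hydroxymethyl)-2-methylcyclopentan-1-ol | OC[C@@H]1[C@@H](C)[C@H](O)C[C@H]1C2COC(C)(C)OC2 | intermediate
27 | 5,6-dihydro-2H-pyran-2-one | O=C1C=CCCO1 | starting material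
28 | (4S)-4-[(2E)-1-{[TBS]oxy}but-2-en-2-yl]oxan-2-one | O=C1C[C@H](CCO1)/C(CO[Si](C)(C)C(C)(C)C)=C\C | intermediate
29 | lithium (3S,4E)-4-({[TBS]oxy}methyl)-3-(2-hydroxyethyl)hex-4-enoate | [Li+].[O-]C(=O)C[C@H](CCO)/C(CO[Si](C)(C)C(C)(C)C)=C\C | intermediate (not isolated)
30 | tert-butyl(dimethyl)silyl (3S,4E)-3-(2-{[TBS]oxy}ethyl)-4-({[TBS]oxy}methyl)hex-4-enoate | CC(C)(C)[Si](C)(C)OC(=O)C[C@H](CCO[Si](C)(C)C(C)(C)C)/C(CO[Si](C)(C)C(C)(C)C)=C\C | intermediate (not isolated)
31 | (3S,4E)-3-(2-{[TBS]oxy}ethyl)-4-({[TBS]oxy}methyl)hex-4-enoic acid | OC(=O)C[C@H](CCO[Si](C)(C)C(C)(C)C)/C(CO[Si](C)(C)C(C)(C)C)=C\C | intermediate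
32 | [(1S,2R,3R,5R)-5-(2,2-dimethyl-1,3-dioxan-5-yl)-3-hydroxy-2-methylcyclopentyl]methyl (3S,4E)-3-(2-{[TBS]oxy}ethyl)-4-({[TBS]oxy}methyl)hex-4-enoate | C(OC(=O)C[C@H](CCO[Si](C)(C)C(C)(C)C)/C(CO[Si](C)(C)C(C)(C)C)=C\C)[C@@H]1[C@@H](C)[C@H](O)C[C@H]1C2COC(C)(C)OC2 | intermediate (not isolated)
33 | {(1S,2R,3R,5R)-5-(2,2-dimethyl-1,3-dioxan-5-yl)-2-methyl-3-{[(3S,4E)-3-(2-{[TBS]oxy}ethyl)-4-({[TBS]oxy}methyl)hex-4-enoyl]oxy}cyclopentyl}methyl (3S,4E)-3-(2-{[TBS]oxy}ethyl)-4-({[TBS]oxy}methyl)hex-4-enoate | C(OC(=O)C[C@H](CCO[Si](C)(C)C(C)(C)C)/C(CO[Si](C)(C)C(C)(C)C)=C\C)[C@@H]1[C@@H](C)[C@H](OC(=O)C[C@H](CCO[Si](C)(C)C(C)(C)C)/C(CO[Si](C)(C)C(C)(C)C)=C\C)C[C@H]1C2COC(C)(C)OC2 | intermediate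
34 | {(1S,2R,3R,5R)-5-(2,2-dimethyl-1,3-dioxan-5-yl)-3-{[(3S,4E)-3-(2-hydroxyethyl)-4-(hydroxymethyl)hex-4-enoyl]oxy}-2-methylcyclopentyl}methyl (3S,4E)-3-(2-hydroxyethyl)-4-(hydroxymethyl)hex-4-enoate | C(OC(=O)C[C@H](CCO)/C(CO)=C\C)[C@@H]1[C@@H](C)[C@H](OC(=O)C[C@H](CCO)/C(CO)=C\C)C[C@H]1C2COC(C)(C)OC2 | intermediate
35 | {(1S,2R,3R,5R)-5-(2,2-dimethyl-1,3-dioxan-5-yl)-3-{[(3S,4E)-4-formyl-3-(2-oxoethyl)hex-4-enoyl]oxy}-2-methylcyclopentyl}methyl (3S,4E)-4-formyl-3-(2-oxoethyl)hex-4-enoate | C(OC(=O)C[C@H](CC=O)/C(C=O)=C\C)[C@@H]1[C@@H](C)[C@H](OC(=O)C[C@H](CC=O)/C(C=O)=C\C)C[C@H]1C2COC(C)(C)OC2 | intermediate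
36 | {(1S,2R,3R,5R)-5-(1,3-dihydroxypropan-2-yl)-3-{[(3S,4E)-4-formyl-3-(2-oxoethyl)hex-4-enoyl]oxy}-2-methylcyclopentyl}methyl (3S,4E)-4-formyl-3-(2-oxoethyl)hex-4-enoate | C/C=C(/C=O)[C@@H](CC=O)CC(=O)OC[C@@H]1[C@@H](C)[C@H](OC(=O)C[C@H](CC=O)/C(C=O)=C\C)C[C@H]1C(CO)CO | target

## Step count and least certain steps

Total: 23 steps. Longest linear sequence: 18 steps (steps 1–4, 8–17 and 20–23, from 1 through 8, 14, 19 and 26 to 36).

Step 12 (key step). The most likely failure is erosion of diastereoselectivity. It could arise from loss of the allyl geometry by metallotropic shift before ring closure, or from too weak a facial bias from the single resident centre. Reductive loss of bromine or oligomerisation are lesser risks. The fallback replaces the organochromium formed in the flask by an isolable, configurationally stable allylstannane closed under Lewis acid. It sets out from 17: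
- Displacement of the bromide with Bu3SnLi (THF, −78 °C) should give methyl (3S,4E)-3-(2,2-dimethyl-1,3-dioxan-5-yl)-4-[(tributylstannyl)methyl]hex-4-enoate F1.
- i-Bu2AlH at −78 °C should give (3S,4E)-3-(2,2-dimethyl-1,3-dioxan-5-yl)-4-[(tributylstannyl)methyl]hex-4-enal F2.
- BF3·OEt2 in CH2Cl2 at −78 °C should close the ring by SE2′ attack on the aldehyde through an open transition state, an independent stereochemical channel that comes back to the route at 19.

Step 8. The most likely failure is slow insertion of the β-branched enoate into the hindered alkenyl–rhodium species, so that protodeboronation or β-oxygen elimination of the alkenyl group takes over; incomplete enantiofacial control is the second risk. The fallback is an auxiliary-controlled cuprate addition. It sets out from 11: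
- Horner–Wadsworth–Emmons reaction with diethyl {2-[(4S)-4-benzyl-2-oxo-1,3-oxazolidin-3-yl]-2-oxoethyl}phosphonate should give (4S)-4-benzyl-3-[(2E)-3-(2,2-dimethyl-1,3-dioxan-5-yl)prop-2-enoyl]-1,3-oxazolidin-2-one F3.
- The magnesium cuprate made from 5 (t-BuLi, then MgBr2·OEt2 and CuBr·SMe2, THF, −78 °C) should add anti to the benzyl group of the chelated imide to give (4S)-4-benzyl-3-[(3S,4E)-4-({[TBS]oxy}methyl)-3-(2,2-dimethyl-1,3-dioxan-5-yl)hex-4-enoyl]-1,3-oxazolidin-2-one F4.
- Methanolysis with MeOMgBr (MeOH/THF, 0 °C) comes back to the route at 14.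

Step 18. The same catalytic failure modes apply (competing protodeboronation and loss of the alkenyl group), although the cyclic enoate is the better acceptor. The fallback sets out from 5:
- Its magnesium cuprate is added to (4R)-4-benzyl-3-[(2E)-5-{[TBS]oxy}pent-2-enoyl]-1,3-oxazolidin-2-one F5, itself made from 3-{[TBS]oxy}propanal and the enantiomeric oxazolidinone phosphonate.
- This should give (4R)-4-benzyl-3-[(3S,4E)-3-(2-{[TBS]oxy}ethyl)-4-({[TBS]oxy}methyl)hex-4-enoyl]-1,3-oxazolidin-2-one F6.
- Cleavage with LiOH/H2O2 (THF/H2O, 0 °C) comes back to the route at 31.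

Step 21. The most likely failure is lactonisation of the liberated δ-hydroxy esters, in which either hydroxyl of an acyl chain attacks its own ester and expels the core alcohol. The fallback avoids free hydroxy esters by changing the silyl group and the unmasking method. It sets out from 28:
- HF·pyridine should give (4S)-4-[(2E)-1-hydroxybut-2-en-2-yl]oxan-2-one F7.
- Saponification, persilylation with Et3SiCl/imidazole and K2CO3/MeOH treatment (as in step 19) should give (3S,4E)-3-{2-[(triethylsilyl)oxy]ethyl}-4-{[(triethylsilyl)oxy]methyl}hex-4-enoic acid F8.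
- Esterification with 26 as in step 20 should give {(1S,2R,3R,5R)-5-(2,2-dimethyl-1,3-dioxan-5-yl)-2-methyl-3-{[(3S,4E)-3-{2-[(triethylsilyl)oxy]ethyl}-4-{[(triethylsilyl)oxy]methyl}hex-4-enoyl]oxy}cyclopentyl}methyl (3S,4E)-3-{2-[(triethylsilyl)oxy]ethyl}-4-{[(triethylsilyl)oxy]methyl}hex-4-enoate F9.
- Swern conditions in excess convert primary triethylsilyl ethers directly into aldehydes, which comes back to the route at 35 without a tetraol stage.

## Further compounds

F1 | step 12 | methyl (3S,4E)-3-(2,2-dimethyl-1,3-dioxan-5-yl)-4-[(tributylstannyl)methyl]hex-4-enoate | COC(=O)C[C@@H](C1COC(C)(C)OC1)/C(C[Sn](CCCC)(CCCC)CCCC)=C\C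
F2 | step 12 | (3S,4E)-3-(2,2-dimethyl-1,3-dioxan-5-yl)-4-[(tributylstannyl)methyl]hex-4-enal | O=CC[C@@H](C1COC(C)(C)OC1)/C(C[Sn](CCCC)(CCCC)CCCC)=C\C
F3 | step 8 | (4S)-4-benzyl-3-[(2E)-3-(2,2-dimethyl-1,3-dioxan-5-yl)prop-2-enoyl]-1,3-oxazolidin-2-one | O=C(/C=C/C1COC(C)(C)OC1)N1[C@@H](Cc2ccccc2)COC1=O
F4 | step 8 | (4S)-4-benzyl-3-[(3S,4E)-4-({[TBS]oxy}methyl)-3-(2,2-dimethyl-1,3-dioxan-5-yl)hex-4-enoyl]-1,3-oxazolidin-2-one | O=C(C[C@@H](C1COC(C)(C)OC1)/C(CO[Si](C)(C)C(C)(C)C)=C\C)N1[C@@H](Cc2ccccc2)COC1=O
F5 | step 18 | (4R)-4-benzyl-3-[(2E)-5-{[TBS]oxy}pent-2-enoyl]-1,3-oxazolidin-2-one | O=C(/C=C/CCO[Si](C)(C)C(C)(C)C)N1[C@H](Cc2ccccc2)COC1=O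
F6 | step 18 | (4R)-4-benzyl-3-[(3S,4E)-3-(2-{[TBS]oxy}ethyl)-4-({[TBS]oxy}methyl)hex-4-enoyl]-1,3-oxazolidin-2-one | O=C(C[C@H](CCO[Si](C)(C)C(C)(C)C)/C(CO[Si](C)(C)C(C)(C)C)=C\C)N1[C@H](Cc2ccccc2)COC1=O
F7 | step 21 | (4S)-4-[(2E)-1-hydroxybut-2-en-2-yl]oxan-2-one | O=C1C[C@H](CCO1)/C(CO)=C\C
F8 | step 21 | (3S,4E)-3-{2-[(triethylsilyl)oxy]ethyl}-4-{[(triethylsilyl)oxy]methyl}hex-4-enoic acid | OC(=O)C[C@H](CCO[Si](CC)(CC)CC)/C(CO[Si](CC)(CC)CC)=C\C
F9 | step 21 | {(1S,2R,3R,5R)-5-(2,2-dimethyl-1,3-dioxan-5-yl)-2-methyl-3-{[(3S,4E)-3-{2-[(triethylsilyl)oxy]ethyl}-4-{[(triethylsilyl)oxy]methyl}hex-4-enoyl]oxy}cyclopentyl}methyl (3S,4E)-3-{2-[(triethylsilyl)oxy]ethyl}-4-{[(triethylsilyl)oxy]methyl}hex-4-enoate | C(OC(=O)C[C@H](CCO[Si](CC)(CC)CC)/C(CO[Si](CC)(CC)CC)=C\C)[C@@H]1[C@@H](C)[C@H](OC(=O)C[C@H](CCO[Si](CC)(CC)CC)/C(CO[Si](CC)(CC)CC)=C\C)C[C@H]1C2COC(C)(C)OC2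
A1 | alternative 1 | (4R)-4-{[TBS]oxy}cyclopent-2-en-1-one | O=C1C[C@@H](O[Si](C)(C)C(C)(C)C)C=C1
A2 | alternative 1 | (2S,3R,4R)-4-{[TBS]oxy}-2-(hydroxymethyl)-3-methylcyclopentan-1-one | OC[C@@H]1[C@@H](C)[C@H](O[Si](C)(C)C(C)(C)C)CC1=O
A3 | alternative 2 | dimethyl 2-[(3R,4R)-3-{[TBS]oxy}-4-methyl-6-oxohexylidene]propanedioate | O=CC[C@@H](C)[C@H](O[Si](C)(C)C(C)(C)C)CC=C(C(=O)OC)C(=O)OC
A4 | alternative 2 | dimethyl 2-[(1R,2S,3R,4R)-4-{[TBS]oxy}-2-formyl-3-methylcyclopentyl]propanedioate | O=C[C@@H]1[C@@H](C)[C@H](O[Si](C)(C)C(C)(C)C)C[C@H]1C(C(=O)OC)C(=O)OC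
A5 | alternative 3 | {(1S,2R,3R,5R)-5-(2,2-dimethyl-1,3-dioxan-5-yl)-2-methyl-3-{[(2E)-5-{[TBS]oxy}pent-2-enoyl]oxy}cyclopentyl}methyl (2E)-5-{[TBS]oxy}pent-2-enoate | C(OC(=O)/C=C/CCO[Si](C)(C)C(C)(C)C)[C@@H]1[C@@H](C)[C@H](OC(=O)/C=C/CCO[Si](C)(C)C(C)(C)C)C[C@H]1C2COC(C)(C)OC2
A6 | alternative 3 | {(1S,2R,3R,5R)-5-(2,2-dimethyl-1,3-dioxan-5-yl)-2-methyl-3-{[(3S,4E)-3-(2-{[TBS]oxy}ethyl)-4-({[TBS]oxy}methyl)hex-4-enoyl]oxy}cyclopentyl}methyl (3S,4E)-3-(2-{[TBS]oxy}ethyl)-4-({[TBS]oxy}methyl)hex-4-enoate (identical with 33) | C(OC(=O)C[C@H](CCO[Si](C)(C)C(C)(C)C)/C(CO[Si](C)(C)C(C)(C)C)=C\C)[C@@H]1[C@@H](C)[C@H](OC(=O)C[C@H](CCO[Si](C)(C)C(C)(C)C)/C(CO[Si](C)(C)C(C)(C)C)=C\C)C[C@H]1C2COC(C)(C)OC2
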